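**Retrosynthetic overview**
- Feature: ring A carries OH, prenyl, OMe and prenyl on C5 to C8, the pattern of a 1,1,3-trioxygenated 2,4-diprenylbuta-1,3-diene. Its other two carbons, C4a and C8a, are the alpha and beta carbons of the free C=C of a monocyclic 4-pyranone (ring C).
- Target 19 comes from bis-MOM ether 18. Cutting C8–C8a and C4a–C5 of 18 gives silyl ketene acetal diene 6 and 5-(p-tolylsulfinyl)-4-pyranone 15; the sulfinyl group activates, directs, and then leaves as the sulfenic acid.
- Diene 6 comes from methyl acetoacetate 1 and two prenyl bromides 2: gamma-alkylation, alpha-alkylation, O-methylation, O-silylation.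
- Dienophile 15 comes from pyromeconic acid 7 (ring C) and boronate 10 (ring B): C2 iodination, MOM protection, Suzuki coupling, C5 iodination, iodine–magnesium exchange with sulfinylation.
- Ring order: rings C and B are bought and joined at C2–C1'; ring A is formed last, in step 11.

Key step: step 11

Assumption: 5 and 6 may form as E/Z mixtures and 15 is racemic at sulfur, so the drawn isomers stand for these mixtures because aromatisation of ring A erases every such element; 7 and 10 are taken as purchasable.

**Step 1**
Reactants: 1 methyl acetoacetate; 2 prenyl bromide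
Product: 3 methyl 7-methyl-3-oxooct-6-enoate
Conditions: NaH, THF, 0 °C; n-BuLi, 0 °C; 2, 0 °C to rt; dil. HCl
Reagents that add atoms: none
Why: Weiler-type gamma-alkylation, in which double deprotonation makes the terminal carbon the most basic and most nucleophilic site, so it takes up the allylic bromide by SN2 before the stabilised alpha position reacts.

**Step 2**
Reactants: 3 methyl 7-methyl-3-oxooct-6-enoate; 2 prenyl bromide
Product: 4 methyl 7-methyl-2-(3-methylbut-2-enyl)-3-oxooct-6-enoate (racemic)
Conditions: NaH (1 equiv), THF, 0 °C; 2 (1 equiv), 0 °C to rt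
Reagents that add atoms: none
Why: Acetoacetic ester alkylation, in which the stabilised sodium enolate is C-alkylated by the soft allylic bromide, one equivalent each of base and halide limits dialkylation, and the new C2 stereocentre forms racemic and is erased in step 3.

**Step 3**
Reactants: 4 methyl 7-methyl-2-(3-methylbut-2-enyl)-3-oxooct-6-enoate
Product: 5 methyl (2E)-3-methoxy-7-methyl-2-(3-methylbut-2-enyl)octa-2,6-dienoate
Conditions: KN(SiMe3)2, THF–DMPU, −78 °C; Me2SO4, −78 to 0 °C
Reagents that add atoms: dimethyl sulfate, COS(=O)(=O)OC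
Why: Enolate O-alkylation, in which a dissociated potassium enolate in a dipolar aprotic medium meets the hard methylating agent at oxygen, C-methylation would have to build a crowded quaternary carbon, and the base-only conditions spare both prenyl alkenes.

**Step 4**
Reactants: 5 methyl (2E)-3-methoxy-7-methyl-2-(3-methylbut-2-enyl)octa-2,6-dienoate
Product: 6 (1E,3Z)-1,3-dimethoxy-7-methyl-2-(3-methylbut-2-enyl)-1-(trimethylsilyloxy)octa-1,3,6-triene
Conditions: LiN(i-Pr)2 (LDA), THF, −78 °C; Me3SiCl, −78 °C to rt; pentane, filtration, no aqueous work-up, used crude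
Reagents that add atoms: chlorotrimethylsilane, C[Si](C)(C)Cl
Why: Standard Brassard-diene preparation, in which LDA removes a C4 (gamma) proton of the beta-methoxy enoate, the extended ester enolate is silylated on oxygen, and allylic strain against the substituted C2 should place the C4 side chain trans to C2, on the outside of the s-cis diene.

**Step 5**
Reactants: 7 3-hydroxy-4H-pyran-4-one (pyromeconic acid)
Product: 8 3-hydroxy-2-iodo-4H-pyran-4-one
Conditions: NIS, MeCN, 0 °C to rt, dark
Reagents that add atoms: N-iodosuccinimide, O=C1CCC(=O)N1I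
Why: Electrophilic substitution of an enol, in which the 3-OH pushes electron density onto C2, the position where 3-hydroxy-4-pyranones take up halogen, Mannich and aldol electrophiles.

**Step 6**
Reactants: 8 3-hydroxy-2-iodo-4H-pyran-4-one
Product: 9 2-iodo-3-(methoxymethoxy)-4H-pyran-4-one
Conditions: MOMCl, i-Pr2NEt, CH2Cl2, 0 °C to rt
Reagents that add atoms: chloromethyl methyl ether, COCCl
Why: Williamson-type O-alkylation of the acidic enol by the reactive alpha-chloro ether under amine base, which masks the metal-chelating 3-hydroxy-4-one unit before the palladium and magnesium chemistry.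

**Step 7**
Reactants: 10 2-methoxy-5-(4,4,5,5-tetramethyl-1,3,2-dioxaborolan-2-yl)phenol
Product: 11 2-[4-methoxy-3-(methoxymethoxy)phenyl]-4,4,5,5-tetramethyl-1,3,2-dioxaborolane
Conditions: MOMCl, i-Pr2NEt, CH2Cl2, 0 °C to rt
Reagents that add atoms: chloromethyl methyl ether, COCCl
Why: Phenol O-alkylation that leaves the pinacol boronate untouched and removes the phenoxide that could otherwise displace the vinylogous acyl iodide of 9 in step 8.

**Step 8**
Reactants: 9 2-iodo-3-(methoxymethoxy)-4H-pyran-4-one; 11 2-[4-methoxy-3-(methoxymethoxy)phenyl]-4,4,5,5-tetramethyl-1,3,2-dioxaborolane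
Product: 12 3-(methoxymethoxy)-2-[4-methoxy-3-(methoxymethoxy)phenyl]-4H-pyran-4-one
Conditions: Pd(dppf)Cl2 (cat.), K2CO3, dioxane–H2O, 70 °C
Reagents that add atoms: none
Why: Suzuki–Miyaura coupling, in which zerovalent palladium inserts readily into the C2–I bond at the beta position of the enone, and carbonate at moderate temperature is mild enough for the pyranone ring.

**Step 9**
Reactants: 12 3-(methoxymethoxy)-2-[4-methoxy-3-(methoxymethoxy)phenyl]-4H-pyran-4-one
Product: 13 5-iodo-3-(methoxymethoxy)-2-[4-methoxy-3-(methoxymethoxy)phenyl]-4H-pyran-4-one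
Conditions: I2, pyridine, DMAP (cat.), CH2Cl2, rt, dark
Reagents that add atoms: iodine, II
Why: Johnson-type alpha-iodination of a cyclic enone, in which the amine adds reversibly to the unsubstituted C6, the dienolate takes iodine at C5 (the only alpha C–H) and loss of the amine restores the pyranone, while iodine without oxidant or Lewis acid leaves the dialkoxyphenyl ring B and the MOM acetals alone.

**Step 10**
Reactants: 13 5-iodo-3-(methoxymethoxy)-2-[4-methoxy-3-(methoxymethoxy)phenyl]-4H-pyran-4-one
Product: 15 3-(methoxymethoxy)-2-[4-methoxy-3-(methoxymethoxy)phenyl]-5-(4-methylphenylsulfinyl)-4H-pyran-4-one (racemic at sulfur), via 5-chloromagnesio pyranone 14 (not isolated)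
Conditions: i-PrMgCl·LiCl, THF, −40 °C; cannulated into methyl 4-methylbenzenesulfinate, THF, −78 to −20 °C; aq. NH4Cl
Reagents that add atoms: methyl 4-methylbenzenesulfinate, COS(=O)c1ccc(C)cc1; isopropylmagnesium chloride–lithium chloride, CC(C)[Mg]Cl.[Li+].[Cl-] (supplies the MgCl of 14 only)
Why: Iodine–magnesium exchange on an alpha-iodo vinylogous ester followed by Andersen-type substitution at sulfur, in which the exchange is fast in the cold because the carbonyl oxygen stabilises the sp2 carbanion, the vinylogous ester carbonyl is a poor electrophile, inverse addition keeps the organomagnesium away from product, and the racemic sulfinate makes the sulfur stereocentre racemic.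

**Step 11**
Reactants: 6 (1E,3Z)-1,3-dimethoxy-7-methyl-2-(3-methylbut-2-enyl)-1-(trimethylsilyloxy)octa-1,3,6-triene; 15 3-(methoxymethoxy)-2-[4-methoxy-3-(methoxymethoxy)phenyl]-5-(4-methylphenylsulfinyl)-4H-pyran-4-one
Product: 18 5-hydroxy-7-methoxy-3-(methoxymethoxy)-2-[4-methoxy-3-(methoxymethoxy)phenyl]-6,8-bis(3-methylbut-2-enyl)chromen-4-one, via cis-fused cycloadduct 16 (not isolated), via 5-O-trimethylsilyl chromone 17 (not isolated)
Conditions: 6 (excess), PhMe, rt to 80 °C; then MeOH, SiO2, rt
Reagents that add atoms: none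
Why: Proposed new method: the nucleophilic terminus C4 of 6 bonds to C6 of 15, which is beta to both the carbonyl and the sulfinyl group, and the alpha-sulfinyl carbon C5 closes on the silyloxy(methoxy)-substituted C1 in a strongly asynchronous, suprafacial [4+2] addition that forms C8–C8a and C4a–C5 and closes ring A as a six-membered carbocycle in the intermolecular cycloaddition mode (four diene carbons plus two pyranone carbons). Suprafacial addition places the sulfinyl group on C4a and the hydrogen on C8a of 16 on the same face, the geometry needed for thermal syn-elimination of 4-methylbenzenesulfenic acid to create C4a=C8a, after which the C5 mixed acetal loses its methoxy group together with C8–H and gives aromatic silyl ether 17, which methanol cleaves to the chelated 5-phenol 18 with O7 still methylated. The closest known reactions are the cycloaddition–aromatisation of Brassard-type dienes with halo- and sulfinylquinones and of 3-sulfinyl- or 3-acylchromones with siloxydienes, whereas a monocyclic 4-pyranone has not served as the two-carbon partner. The four carbon stereocentres of 16 and its sulfur centre need no control, because aromatisation erases all of them and 18 has none. The step needs regioselectivity, secured by matched polarisation, since the ketene acetal makes C4 of the diene the donor end and both acceptor groups make C6 of the pyranone the acceptor end, so the acetal carbon ends at C5 beside C4a and the prenyl-bearing terminus at C8. It also needs site selectivity, secured because C5=C6 is the only activated and sterically open C=C, C2=C3 being tetrasubstituted and donor-substituted and the prenyl alkenes unactivated.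

**Step 12**
Reactants: 18 5-hydroxy-7-methoxy-3-(methoxymethoxy)-2-[4-methoxy-3-(methoxymethoxy)phenyl]-6,8-bis(3-methylbut-2-enyl)chromen-4-one
Product: 19 3,5-dihydroxy-2-(3-hydroxy-4-methoxyphenyl)-7-methoxy-6,8-bis(3-methylbut-2-enyl)chromen-4-one (target)
Conditions: 3 M aq. HCl, MeOH, 40 °C
Reagents that add atoms: none
Why: Acid-catalysed acetal exchange (MOM cleavage) as practised on prenylated flavonoids, which is tolerable here because O7 is methylated and the 5-OH, the only hydroxyl next to a prenyl group, is held in the hydrogen bond to C4=O and is therefore slow to add to the alkene.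

**Compound list**
1 | methyl acetoacetate | COC(=O)CC(C)=O | starting material
2 | prenyl bromide (1-bromo-3-methylbut-2-ene) | CC(C)=CCBr | starting material
3 | methyl 7-methyl-3-oxooct-6-enoate | COC(=O)CC(=O)CCC=C(C)C | intermediate
4 | methyl 7-methyl-2-(3-methylbut-2-enyl)-3-oxooct-6-enoate (racemic) | COC(=O)C(CC=C(C)C)C(=O)CCC=C(C)C | intermediate
5 | methyl (2E)-3-methoxy-7-methyl-2-(3-methylbut-2-enyl)octa-2,6-dienoate | COC(=O)/C(CC=C(C)C)=C(/OC)CCC=C(C)C | intermediate
6 | (1E,3Z)-1,3-dimethoxy-7-methyl-2-(3-methylbut-2-enyl)-1-(trimethylsilyloxy)octa-1,3,6-triene | CO/C(O[Si](C)(C)C)=C(/CC=C(C)C)\C(OC)=C\CC=C(C)C | intermediate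
7 | 3-hydroxy-4H-pyran-4-one (pyromeconic acid) | Oc1coccc1=O | starting material
8 | 3-hydroxy-2-iodo-4H-pyran-4-one | Oc1c(I)occc1=O | intermediate
9 | 2-iodo-3-(methoxymethoxy)-4H-pyran-4-one | COCOc1c(I)occc1=O | intermediate
10 | 2-methoxy-5-(4,4,5,5-tetramethyl-1,3,2-dioxaborolan-2-yl)phenol | COc1ccc(B2OC(C)(C)C(C)(C)O2)cc1O | starting material
11 | 2-[4-methoxy-3-(methoxymethoxy)phenyl]-4,4,5,5-tetramethyl-1,3,2-dioxaborolane | COCOc1cc(B2OC(C)(C)C(C)(C)O2)ccc1OC | intermediate
12 | 3-(methoxymethoxy)-2-[4-methoxy-3-(methoxymethoxy)phenyl]-4H-pyran-4-one | COCOc1c(-c2ccc(OC)c(OCOC)c2)occc1=O | intermediate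
13 | 5-iodo-3-(methoxymethoxy)-2-[4-methoxy-3-(methoxymethoxy)phenyl]-4H-pyran-4-one | COCOc1c(-c2ccc(OC)c(OCOC)c2)occ(I)c1=O | intermediate
14 | 5-chloromagnesio-3-(methoxymethoxy)-2-[4-methoxy-3-(methoxymethoxy)phenyl]-4H-pyran-4-one (not isolated) | COCOc1c(-c2ccc(OC)c(OCOC)c2)occ([Mg]Cl)c1=O | intermediate
15 | 3-(methoxymethoxy)-2-[4-methoxy-3-(methoxymethoxy)phenyl]-5-(4-methylphenylsulfinyl)-4H-pyran-4-one (racemic at sulfur) | COCOc1c(-c2ccc(OC)c(OCOC)c2)occ(S(=O)c2ccc(C)cc2)c1=O | intermediate
16 | 5,7-dimethoxy-3-(methoxymethoxy)-2-[4-methoxy-3-(methoxymethoxy)phenyl]-6,8-bis(3-methylbut-2-enyl)-4a-(4-methylphenylsulfinyl)-5-(trimethylsilyloxy)-4a,5,8,8a-tetrahydrochromen-4-one (cis-fused, sulfinyl on C4a and H on C8a on the same face; racemic; mixture at C5, C8 and sulfur; not isolated) | COCOC1=C(c3ccc(OC)c(OCOC)c3)O[C@@H]2C(CC=C(C)C)C(OC)=C(CC=C(C)C)C(OC)(O[Si](C)(C)C)[C@]2(S(=O)c4ccc(C)cc4)C1=O | intermediate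
17 | 7-methoxy-3-(methoxymethoxy)-2-[4-methoxy-3-(methoxymethoxy)phenyl]-6,8-bis(3-methylbut-2-enyl)-5-(trimethylsilyloxy)chromen-4-one (not isolated) | COCOc1c(-c2ccc(OC)c(OCOC)c2)oc2c(CC=C(C)C)c(OC)c(CC=C(C)C)c(O[Si](C)(C)C)c2c1=O | intermediate
18 | 5-hydroxy-7-methoxy-3-(methoxymethoxy)-2-[4-methoxy-3-(methoxymethoxy)phenyl]-6,8-bis(3-methylbut-2-enyl)chromen-4-one | COCOc1c(-c2ccc(OC)c(OCOC)c2)oc2c(CC=C(C)C)c(OC)c(CC=C(C)C)c(O)c2c1=O | intermediate
19 | 3,5-dihydroxy-2-(3-hydroxy-4-methoxyphenyl)-7-methoxy-6,8-bis(3-methylbut-2-enyl)chromen-4-one (no stereocentre) | COc1ccc(-c2oc3c(CC=C(C)C)c(OC)c(CC=C(C)C)c(O)c3c(=O)c2O)cc1O | target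

**Total step count:** 12
**Longest linear sequence:** 7 steps (7 → 8 → 9 → 12 → 13 → 15 → 18 → 19; steps 5, 6, 8, 9, 10, 11, 12)

**Steps most likely to fail**

1. **Step 11.**
- What may go wrong: the two C–C bonds may not form in one event.
  - After the first bond at C6 the enolate may expel the ring oxygen and open ring C.
  - The silyl group may migrate to the sulfinyl or carbonyl oxygen, a Pummerer-type diversion.
  - The acid released during aromatisation may protonate diene that has not yet reacted.
- Fallback (known chemistry; ring A is bought and ring C is built last): it sets out from prenyl bromide 2. This C-alkylates commercial 2,4,6-trihydroxyacetophenone twice (KOH, H2O, 0 °C) to give 1-[2,4,6-trihydroxy-3,5-bis(3-methylbut-2-enyl)phenyl]ethanone F1. The one hydroxyl that is not hydrogen-bonded to the acetyl group is methylated (Me2SO4, K2CO3, acetone) to 1-[2,6-dihydroxy-4-methoxy-3,5-bis(3-methylbut-2-enyl)phenyl]ethanone F2. One of the two equivalent chelated hydroxyls is then protected (MOMCl, i-Pr2NEt) to 1-[2-hydroxy-4-methoxy-6-(methoxymethoxy)-3,5-bis(3-methylbut-2-enyl)phenyl]ethanone F3. Commercial isovanillin and MOMCl give 4-methoxy-3-(methoxymethoxy)benzaldehyde F4. Claisen–Schmidt condensation of F3 with F4 (KOH, EtOH) should give (E)-1-[2-hydroxy-4-methoxy-6-(methoxymethoxy)-3,5-bis(3-methylbut-2-enyl)phenyl]-3-[4-methoxy-3-(methoxymethoxy)phenyl]prop-2-en-1-one F5. Algar–Flynn–Oyamada oxidation (H2O2, NaOH, MeOH, cold), which does not touch isolated alkenes, closes ring C to 3-hydroxy-7-methoxy-5-(methoxymethoxy)-2-[4-methoxy-3-(methoxymethoxy)phenyl]-6,8-bis(3-methylbut-2-enyl)chromen-4-one F6. The conditions of step 12 remove both MOM groups, and the route is rejoined at target 19.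

2. **Step 10.**
- What may go wrong:
  - The isopropyl Grignard reagent, or the magnesiated pyranone, may add to C6 or C4 of a second pyranone molecule.
  - The organomagnesium may attack the newly formed, strongly electrophilic sulfinyl pyranone.
- Fallback (no organomagnesium): it sets out from 13. Palladium-catalysed C–S coupling (Pd2(dba)3, Xantphos, 4-methylbenzenethiol, i-Pr2NEt, dioxane, 80 °C) should give 3-(methoxymethoxy)-2-[4-methoxy-3-(methoxymethoxy)phenyl]-5-(4-methylphenylsulfanyl)-4H-pyran-4-one F7. One equivalent of mCPBA (CH2Cl2, −78 to −20 °C) oxidises it to the sulfoxide, and the route is rejoined at 15.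

3. **Step 9.**
- What may go wrong: the cross-conjugated pyranone may accept the amine too poorly and attack iodine too weakly, so the iodination stalls. Forcing it with stronger iodinating agents would bring halogenation of ring B and loss of MOM groups into play.
- Fallback (C5 is halogenated before ring B is present): it sets out from 9. Classical electrophilic bromination at the alpha carbon of the 4-pyranone (NBS, MeCN) gives 5-bromo-2-iodo-3-(methoxymethoxy)-4H-pyran-4-one F8. Suzuki coupling with 11 under the conditions of step 8 takes place at the C–I bond only and gives 5-bromo-3-(methoxymethoxy)-2-[4-methoxy-3-(methoxymethoxy)phenyl]-4H-pyran-4-one F9. This bromide undergoes the palladium-catalysed thiolation described above to the sulfide F7, and oxidation with mCPBA rejoins the route at 15, bypassing 13 and 14.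

**Further compounds**
F1 | step 11 | 1-[2,4,6-trihydroxy-3,5-bis(3-methylbut-2-enyl)phenyl]ethanone | CC(=O)c1c(O)c(CC=C(C)C)c(O)c(CC=C(C)C)c1O
F2 | step 11 | 1-[2,6-dihydroxy-4-methoxy-3,5-bis(3-methylbut-2-enyl)phenyl]ethanone | CC(=O)c1c(O)c(CC=C(C)C)c(OC)c(CC=C(C)C)c1O
F3 | step 11 | 1-[2-hydroxy-4-methoxy-6-(methoxymethoxy)-3,5-bis(3-methylbut-2-enyl)phenyl]ethanone | CC(=O)c1c(O)c(CC=C(C)C)c(OC)c(CC=C(C)C)c1OCOC
F4 | step 11 | 4-methoxy-3-(methoxymethoxy)benzaldehyde | COCOc1cc(C=O)ccc1OC
F5 | step 11 | (E)-1-[2-hydroxy-4-methoxy-6-(methoxymethoxy)-3,5-bis(3-methylbut-2-enyl)phenyl]-3-[4-methoxy-3-(methoxymethoxy)phenyl]prop-2-en-1-one | COCOc1cc(/C=C/C(=O)c2c(O)c(CC=C(C)C)c(OC)c(CC=C(C)C)c2OCOC)ccc1OC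
F6 | step 11 | 3-hydroxy-7-methoxy-5-(methoxymethoxy)-2-[4-methoxy-3-(methoxymethoxy)phenyl]-6,8-bis(3-methylbut-2-enyl)chromen-4-one | COCOc1cc(-c2oc3c(CC=C(C)C)c(OC)c(CC=C(C)C)c(OCOC)c3c(=O)c2O)ccc1OC
F7 | step 10 | 3-(methoxymethoxy)-2-[4-methoxy-3-(methoxymethoxy)phenyl]-5-(4-methylphenylsulfanyl)-4H-pyran-4-one | COCOc1c(-c2ccc(OC)c(OCOC)c2)occ(Sc2ccc(C)cc2)c1=O
F8 | step 9 | 5-bromo-2-iodo-3-(methoxymethoxy)-4H-pyran-4-one | COCOc1c(I)occ(Br)c1=O
F9 | step 9 | 5-bromo-3-(methoxymethoxy)-2-[4-methoxy-3-(methoxymethoxy)phenyl]-4H-pyran-4-one | COCOc1c(-c2ccc(OC)c(OCOC)c2)occ(Br)c1=O
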